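## Retrosynthetic overview

1. Target 16 ⇒ pyronylmethyl acylphloroglucinol 14 + prenal 11: the pyran ring of the chromene is closed last, by oxa-6π electrocyclisation of vinyl o-quinone methide 15, the ring closure presumed to operate in the plant.
2. 14 ⇒ acylphloroglucinol 4 + one-carbon iminium salt 10 + pyranone 9: the methylene bridge is made through o-quinone methide 13.
3. 9 ⇒ pentan-3-one 5 + malonyl dichloride 6: enol-lactonisation of triketide acyl chloride 8, a laboratory copy of triketide release.
4. 4 ⇒ phloroglucinol 1 + (S)-2-methylbutanoic acid 2, which supplies the only stereocentre.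
5. Ring order: benzene ring bought; pyranone ring in step 2; pyran ring of the chromene last, in step 3.

Assumption: the target is the (2S)-2-methylbutanoyl compound exactly as written in the SMILES, and commercial (S)-2-methylbutanoic acid (≥98% ee) fixes that centre.

## Route

Step 1
Reactants: 1 phloroglucinol (benzene-1,3,5-triol); 2 (S)-2-methylbutanoic acid
Product: 4 (2S)-2-methyl-1-(2,4,6-trihydroxyphenyl)butan-1-one, via acid chloride 3 (not isolated)
Conditions: (COCl)2 (1.0 equiv), HCONMe2 (1 mol%), CH2Cl2, 0 °C → rt; then 1 (1.3 equiv), AlCl3 (4 equiv), CH2Cl2/MeNO2, 0 °C → rt; aq HCl work-up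
Reagents that add atoms: oxalyl chloride, O=C(Cl)C(=O)Cl (its chlorine is held only in intermediate 3; no atom of it stays in 4)
Why: Friedel–Crafts C-acylation, in which the AlCl3-activated acid chloride 3 attacks the triply activated ring of 1 and the chelated aryl ketone–AlCl3 complex is deactivated toward a second acylation; no new stereocentre is made, and the (S) centre from 2 is kept because ketene formation and enolisation are slow at or below room temperature (ee checked by chiral HPLC).

Step 2
Reactants: 5 pentan-3-one; 6 malonyl dichloride (propanedioyl dichloride)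
Product: 9 6-ethyl-4-hydroxy-5-methyl-2H-pyran-2-one, via enol silane 7 (not isolated), via triketide acid chloride 8 (not isolated)
Conditions: Me3SiOTf (1.1 equiv), Et3N (1.05 equiv), CH2Cl2, 0 °C; then 6 (1.0 equiv), −78 °C → rt
Reagents that add atoms: trimethylsilyl trifluoromethanesulfonate, C[Si](C)(C)OS(=O)(=O)C(F)(F)F (its Me3Si group is held only in intermediate 7; no atom of it stays in 9)
Why: Mukaiyama-type C-acylation of the in-situ enol silane by malonyl dichloride (the silyl-enol-ether route to 4-hydroxy-2-pyranones) gives triketide acid chloride 8, whose C5 enol oxygen closes onto the C1 acyl chloride in a six-membered enol-lactonisation and the product tautomerises to the 4-hydroxy-2-pyranone; no stereocentre remains, since the labile C4 of 8 becomes sp2.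

Step 3
Reactants: 4 (2S)-2-methyl-1-(2,4,6-trihydroxyphenyl)butan-1-one; 9 6-ethyl-4-hydroxy-5-methyl-2H-pyran-2-one; 10 N,N-dimethylmethyleneiminium iodide (Eschenmoser's salt); 11 3-methylbut-2-enal (prenal)
Product: 16 6-ethyl-4-hydroxy-3-({5,7-dihydroxy-2,2-dimethyl-8-[(2S)-2-methylbutanoyl]-2H-chromen-6-yl}methyl)-5-methyl-2H-pyran-2-one (the target), via Mannich base hydroiodide 12 (not isolated), via o-quinone methide 13 (not isolated), via pyronylmethyl acylphloroglucinol 14 (not isolated), via vinyl o-quinone methide 15 (not isolated)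
Conditions: 10 (1.0 equiv), MeCN, 0 °C → rt; then 9 (1.2 equiv), NaOAc (1.0 equiv), 50 °C; then 11 (2.0 equiv), 70 °C; one flask
Reagents that add atoms: none
Why: Proposed new method: a one-flask sequence of (a) Mannich C-aminomethylation of 4 by the preformed iminium ion, mono-selective because cationic 12 repels a second iminium ion, (b) acetate-triggered loss of Me2NH to o-quinone methide 13 and Michael addition of the C3 enol carbon of 9 to give 14, and (c) Knoevenagel-type condensation of the last free ring carbon of 14 with prenal under catalysis by the Me2NH2+ AcO− just released, giving vinyl o-quinone methide 15 whose oxa-6π electrocyclisation closes the pyran ring on the oxygen flanking the acyl group (the ring C=O of 15 is then part of a chelated acyl-dione array, while the other ortho oxygen is hydrogen-bonded to the pyranone), the closest known reactions being Mannich-base/o-quinone-methide couplings of hydroxypyranones with phloroglucinols and amine-salt-catalysed formal [3+3] chromene annulations of 3-alkyl acylphloroglucinols with enals; no new stereocentre forms and the (S) centre is not enolised by the acetate buffer.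

## Compound list

1 | phloroglucinol (benzene-1,3,5-triol) | Oc1cc(O)cc(O)c1 | starting material
2 | (S)-2-methylbutanoic acid | CC[C@H](C)C(=O)O | starting material
3 | (S)-2-methylbutanoyl chloride (not isolated) | CC[C@H](C)C(=O)Cl | intermediate
4 | (2S)-2-methyl-1-(2,4,6-trihydroxyphenyl)butan-1-one | CC[C@H](C)C(=O)c1c(O)cc(O)cc1O | intermediate
5 | pentan-3-one | CCC(=O)CC | starting material
6 | malonyl dichloride | ClC(=O)CC(=O)Cl | starting material
7 | (Z)-3-(trimethylsilyloxy)pent-2-ene (major isomer; the E isomer gives the same product; not isolated) | C/C=C(/CC)O[Si](C)(C)C | intermediate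
8 | 4-methyl-3,5-dioxoheptanoyl chloride (racemic, labile C4; not isolated) | CCC(=O)C(C)C(=O)CC(=O)Cl | intermediate
9 | 6-ethyl-4-hydroxy-5-methyl-2H-pyran-2-one | CCc1oc(=O)cc(O)c1C | intermediate
10 | N,N-dimethylmethyleneiminium iodide | C=[N+](C)C.[I-] | starting material
11 | 3-methylbut-2-enal (prenal) | CC(C)=CC=O | starting material
12 | (2S)-1-{3-[(dimethylamino)methyl]-2,4,6-trihydroxyphenyl}-2-methylbutan-1-one hydroiodide (not isolated) | CC[C@H](C)C(=O)c1c(O)cc(O)c(C[NH+](C)C)c1O.[I-] | intermediate
13 | 3,5-dihydroxy-6-methylidene-2-[(2S)-2-methylbutanoyl]cyclohexa-2,4-dien-1-one (o-quinone methide; not isolated) | CC[C@H](C)C(=O)C1=C(O)C=C(O)C(=C)C1=O | intermediate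
14 | 6-ethyl-4-hydroxy-5-methyl-3-({2,4,6-trihydroxy-3-[(2S)-2-methylbutanoyl]phenyl}methyl)-2H-pyran-2-one (not isolated) | CCc1oc(=O)c(Cc2c(O)cc(O)c(C(=O)[C@@H](C)CC)c2O)c(O)c1C | intermediate
15 | vinyl o-quinone methide from 14 and prenal: the former free ring carbon carries a (Z)-3-methylbut-2-enylidene group and the ring oxygen next to the acyl carbon is a C=O (not isolated) | CCc1oc(=O)c(CC2=C(O)/C(=C/C=C(C)C)C(=O)C(C(=O)[C@@H](C)CC)=C2O)c(O)c1C | intermediate
16 | 6-ethyl-4-hydroxy-3-({5,7-dihydroxy-2,2-dimethyl-8-[(2S)-2-methylbutanoyl]-2H-chromen-6-yl}methyl)-5-methyl-2H-pyran-2-one | CCc1oc(=O)c(Cc2c(O)c3c(c(C(=O)[C@@H](C)CC)c2O)OC(C)(C)C=C3)c(O)c1C | target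

## Step count and risks

Total step count: 3. Longest linear sequence: 2 steps (step 1 then step 3, or step 2 then step 3).

Steps most likely to fail, most risky first:

**Step 3.** Two things can go wrong. The pyran ring may close on the oxygen para to the acyl group, giving the 6-acyl-8-pyronylmethyl isomer. The methylene bridge of 14 may also scramble by retro-Michael fragmentation at 70 °C in the amine buffer. The fallback sets out from 4 and comes back at 16; it closes the chromene first, with the competing oxygen blocked, and makes the bridge last at room temperature: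
- Mono-protection of the most acidic, non-chelated 4-OH of 4 (MeOCH2Cl 1.0 equiv, i-Pr2NEt, CH2Cl2, 0 °C) gives (2S)-1-[2,6-dihydroxy-4-(methoxymethoxy)phenyl]-2-methylbutan-1-one F5.
- Annulation with 11 (ethylenediammonium diacetate 10 mol%, PhMe, 110 °C) can only close on the hydroxyl ortho to the acyl group and gives (2S)-1-[7-hydroxy-5-(methoxymethoxy)-2,2-dimethyl-2H-chromen-8-yl]-2-methylbutan-1-one F6.
- Acetal cleavage (HCl, MeOH, 40 °C) gives (2S)-1-(5,7-dihydroxy-2,2-dimethyl-2H-chromen-8-yl)-2-methylbutan-1-one F7.
- Separately, 9 and 10 (CH2Cl2, rt) give 3-[(dimethylamino)methyl]-6-ethyl-4-hydroxy-5-methyl-2H-pyran-2-one F8. Adding F7, whose C6 is the only free nucleophilic ring carbon, traps the derived methylene-pyrandione and returns to the route at 16.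

**Step 2.** The one-flask double acylation may give 2:1 adducts of 9 with a second malonyl dichloride, or polymer from chlorocarbonylketene. The fallback sets out from 5 and comes back at 9; it separates C-acylation from ring closure:
- 5 is silylated as before, but 7 is isolated by pentane work-up and distillation.
- 7 is C-acylated with the mono-acid chloride methyl 3-chloro-3-oxopropanoate (ZnCl2 10 mol%, CH2Cl2, 0 °C → rt) to the stable triketide ester methyl 4-methyl-3,5-dioxoheptanoate F4.
- Base-mediated enol-lactonisation (DBU, 1,8-diazabicyclo[5.4.0]undec-7-ene, PhMe, 110 °C) closes the ring to 9.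

**Step 1.** The α-stereocentre may partly racemise through the acylium ion or ketene, or di-acylation and O-acylation may lower the yield. The fallback sets out from 2 and comes back at 4; it builds the aromatic ring by a polyketide-type Claisen cyclisation instead of acylating it:
- 2 is converted (1,1'-carbonyldiimidazole, then MeNHOMe·HCl, CH2Cl2, rt) to (2S)-N-methoxy-N,2-dimethylbutanamide F1.
- The dianion of commercial 4-hydroxy-6-methyl-2H-pyran-2-one (LiN(i-Pr)2 2.1 equiv, THF, −78 °C) is acylated at its methyl carbon by F1 to give 4-hydroxy-6-[(3S)-3-methyl-2-oxopentyl]-2H-pyran-2-one F2. The chelated tetrahedral adduct protects the α-centre.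
- Mg(OMe)2 in MeOH at reflux opens the lactone to methyl (8S)-8-methyl-3,5,7-trioxodecanoate F3, which undergoes C6-to-C1 Claisen cyclisation and aromatises to 4.

## Further compounds

F1 | step 1 | (2S)-N-methoxy-N,2-dimethylbutanamide | CC[C@H](C)C(=O)N(C)OC
F2 | step 1 | 4-hydroxy-6-[(3S)-3-methyl-2-oxopentyl]-2H-pyran-2-one | CC[C@H](C)C(=O)Cc1cc(O)cc(=O)o1
F3 | step 1 | methyl (8S)-8-methyl-3,5,7-trioxodecanoate | CC[C@H](C)C(=O)CC(=O)CC(=O)CC(=O)OC
F4 | step 2 | methyl 4-methyl-3,5-dioxoheptanoate (racemic, labile C4) | CCC(=O)C(C)C(=O)CC(=O)OC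
F5 | step 3 | (2S)-1-[2,6-dihydroxy-4-(methoxymethoxy)phenyl]-2-methylbutan-1-one | CC[C@H](C)C(=O)c1c(O)cc(OCOC)cc1O
F6 | step 3 | (2S)-1-[7-hydroxy-5-(methoxymethoxy)-2,2-dimethyl-2H-chromen-8-yl]-2-methylbutan-1-one | CC[C@H](C)C(=O)c1c(O)cc(OCOC)c2C=CC(C)(C)Oc12
F7 | step 3 | (2S)-1-(5,7-dihydroxy-2,2-dimethyl-2H-chromen-8-yl)-2-methylbutan-1-one | CC[C@H](C)C(=O)c1c(O)cc(O)c2C=CC(C)(C)Oc12
F8 | step 3 | 3-[(dimethylamino)methyl]-6-ethyl-4-hydroxy-5-methyl-2H-pyran-2-one | CCc1oc(=O)c(CN(C)C)c(O)c1C
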